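(The earlier runs and the new flask are simulated for substances that don't exist.)

In a closed flask, c(product) plus c(coupling partner) stays constant, apart from what the catalyst holds. Dividing the rate of product formation by the rate of coupling partner loss therefore gives one, and time drops out. Amber reads this way: it stops at 32.6 % of its starting material, against a ratio of charges of 31.8 %, which is within the scatter. The coupling partner is the limiting reagent, so I carry the ceiling yield, charged c(coupling partner) over charged c(starting material), which is 70.0 % for west and north-west alike.

| flask | starting material | coupling partner | precatalyst | temperature | remark | time |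
|---|---|---|---|---|---|---|
| violet | 0.56 M | 0.28 M | 2 mM | −45 °C | run made earlier |  |
| amber | 0.88 M | 0.28 M | 2 mM | −30 °C | run made earlier |  |
| blue | 0.40 M | 0.28 M | 3 mM | −45 °C | run made earlier |  |
| west | 0.40 M | 0.280 M | 2.0 mM | −20 °C |  | 40 h |
| north-west | 0.40 M | 0.280 M | 2.0 mM | −40 °C |  | 40 h |

| run | time / h | product / % |
|---|---|---|
| violet | 15.0 | 0.1 |
| violet | 20.0 | 0 |
| violet | 30.0 | 0 |
| violet | 72.0 | 2.5 |
| violet | 96.0 | 7.3 |
| violet | 192 | 15.8 |
| amber | 12.0 | 3.4 |
| amber | 25.0 | 14.7 |
| amber | 40.0 | 27.8 |
| amber | 50.0 | 31.7 |
| amber | 60.0 | 32.1 |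
| amber | 72.0 | 32.6 |
| blue | 15.0 | 1.8 |
| blue | 40.0 | 3.7 |
| blue | 72.0 | 6.5 |
| blue | 96.0 | 9.0 |
| blue | 192 | 30.3 |

(each reading ± 1 percentage point)

1. the flask that comes out highest in amount of product, in percent of the starting material charged, or "all alike" when all lie within 1.5 percentage points (west / north-west / all alike)
2. product at the end, in percent of the starting material charged, west
3. product at the end, in percent of the starting material charged, north-west

The time scales form a ladder. First comes the lag: amber reads 3.4 % at 12.0 h, while violet still reads 0 % at 30.0 h. Next comes the filling time, the coupling partner charge over the steady rate. Amber climbs at 0.00769 M h⁻¹, so it fills in 36.4 h. Violet climbs late at 4.96 × 10⁻⁴ M h⁻¹, so it needs 565 h, well beyond its last reading.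

West must fill within 40 h. If I take the rate as proportional to c(starting material), west needs 2.00 times amber's rate per charge. Going from −45 °C to −30 °C gained 9.86 times, and west stands hotter still at −20 °C, so I expect west on its ceiling. For north-west, at −40 °C, I reckon from the nearest cold run. Blue, at −45 °C with more precatalyst, reads 3.7 % at 40.0 h, so I expect north-west near that reading, far below the ceiling.

The forecast gives west as highest, with 61 % for west and 4 % for north-west, adding “though catalyst death is possible”. The simulation gives 69.9 % for west and 5.69 % for north-west, so west comes out higher.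

    coupling partner + free catalyst → catalyst intermediate A (k = 1840 M⁻¹ h⁻¹, Ea = 50.0 kJ mol⁻¹)
    catalyst intermediate A → released group + catalyst intermediate B (k = 52.4 h⁻¹, Ea = 60.0 kJ mol⁻¹)
    catalyst intermediate B ⇌ catalyst intermediate C (K = 0.460, k = 49.5 h⁻¹, Ea = 77.0 kJ mol⁻¹, ΔH = −10.0 kJ mol⁻¹)
    starting material + catalyst intermediate C → catalyst intermediate D (k = 115 M⁻¹ h⁻¹, Ea = 53.0 kJ mol⁻¹)
    catalyst intermediate D ⇌ free catalyst + product (K = 3.95 M, k = 3520 h⁻¹, Ea = 57.0 kJ mol⁻¹, ΔH = −44.0 kJ mol⁻¹)
    precatalyst → free catalyst (k = 0.476 h⁻¹, Ea = 75.0 kJ mol⁻¹)
    product + catalyst intermediate C → spent catalyst (k = 0.0738 M⁻¹ h⁻¹, Ea = 67.0 kJ mol⁻¹)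
    (constants at −20 °C)

West stops on the ceiling because its coupling partner is gone, at 0 % of its charge, while 30 % of the starting material remains. With that supply held from shrinking, the same run reaches 87.2 %. In a neighbour of west charged with 0.24 M of starting material, the same ratio of charges is 1.17, above one, so the ceiling passes to the starting material at full conversion. The computed flask gives 89.8 %, with 22 % of the coupling partner left.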